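## Retrosynthetic overview

1. Feature: in the bicyclo[3.3.1]nonane-2,4,9-trione core, the C2–C3–C4 bridge joins a crowded bridgehead (C1, next to the C8 gem-dimethyl carbon) to an open one (C5, next to the C6 methylene). The C7 chain sits exo, which is the position an epimerisable C7 substituent adopts at equilibrium.
2. Late disconnections: catechol and enol deprotection, C3 aroylation, C5 bridgehead prenylation, and the C1'–C2' bond of the geranyl chain. That bond comes from decarboxylative alkenylation of a C7 acetic acid, itself grown from a C7 ester.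
3. Key disconnection C4–C5: ring B (C1–C2–C3–C4–C5–C9) is closed onto ring A (C1–C9–C5–C6–C7–C8). An acylketene released from a tert-butyl β-ketoester arm on C1 is captured by C5 of the C9 enol, used as its triethylsilyl ether.
4. Ring A comes from Hagemann's ester by methyl conjugate addition/aldol, oxidation and asymmetric C1 prenylation. Dehydrogenation and 1,4-hydrosilylation then fix the C9=C5 enol ether, so that only the acetyl methyl group can be carboxylated.
5. Ring order: ring A is bought, ring B is formed in the key step.

Key step: step 7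

Numbering: the core numbering C1–C9 defined above is used for all intermediates, monocyclic ones included.
Assumption: the ligand antipode in step 3 is the one that gives C1 as drawn. The sense of induction on this nucleophile has to be established on the first batch.
Assumption: compounds 6–13 are pairs of C7 epimers with one C1 configuration. Their SMILES leave C7 open, and C7 is fixed in step 8.

## Route

Step 1
Reactants: 1 Hagemann's ester (racemic ethyl 2-methyl-4-oxocyclohex-2-ene-1-carboxylate)
Product: 3 ethyl 3-(1-hydroxyethyl)-2,2-dimethyl-4-oxocyclohexane-1-carboxylate (diastereomer mixture), via lithium enolate 2 (not isolated)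
Conditions: Me2CuLi (1.2 equiv), Et2O, −20 °C; then MeCHO (3 equiv), −78 °C; aq NH4Cl
Reagents that add atoms: lithium dimethylcuprate [Li+].C[Cu-]C; acetaldehyde CC=O
Why: Tandem cuprate conjugate addition–aldol reaction: methyl transfer to the β-carbon creates the C8 gem-dimethyl carbon and leaves enolate 2 regiospecifically across C1–C9, and the small aldehyde can bond to this neopentyl position only through carbon (an acyl halide would largely O-acylate); the stereocentres at C1 and the carbinol carbon vanish in steps 2 and 3, and racemic C7 is reset in step 8.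

Step 2
Reactants: 3 aldol
Product: 4 ethyl 3-acetyl-2,2-dimethyl-4-oxocyclohexane-1-carboxylate (racemic at C7)
Conditions: Dess–Martin periodinane, CH2Cl2, 0 °C → rt
Reagents that add atoms: none
Why: Dess–Martin oxidation of the secondary alcohol under neutral conditions should give the enolised β-diketone without retro-aldol cleavage; no stereocentre is set.

Step 3
Reactants: 4 β-diketone; 5 prenyl acetate
Product: 6 ethyl 3-acetyl-2,2-dimethyl-3-prenyl-4-oxocyclohexane-1-carboxylate (C1 as in the target; both C7 epimers)
Conditions: Pd2(dba)3·CHCl3 (2.5 mol %), trans-DACH-phenyl bis(2-diphenylphosphinobenzamide) ligand (7.5 mol %, antipode chosen for the C1 configuration of 6), Cs2CO3 (1.1 equiv), toluene, 0 °C → rt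
Reagents that add atoms: none
Why: Palladium-catalysed asymmetric allylic alkylation (Tsuji–Trost type) of an unsymmetrical 1,3-diketone: O-allylation is reversible under zerovalent palladium so the hindered carbon C1 wins, the soft enolate attacks the unsubstituted allyl terminus to give the linear prenyl group, and the chiral pocket of the ligand selects the enolate face and so sets C1, while both C7 antipodes of 4 are carried on as epimers.

Step 4
Reactants: 6 prenylated diketone
Product: 7 ethyl 5-acetyl-6,6-dimethyl-5-prenyl-4-oxocyclohex-2-ene-1-carboxylate (C5=C6 enone; C7 labile)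
Conditions: IBX (2.5 equiv), DMSO, 70 °C
Reagents that add atoms: none
Why: IBX-mediated ketone dehydrogenation can act only along C5–C6, because C1 is quaternary and the acetyl group has no β-carbon; it is the first half of a two-step device that marks C5, needed because the C5 methylene and the acetyl methyl group are equally acidic and direct enolisation of 6 would not tell them apart.

Step 5
Reactants: 7 enone
Product: 8 triethylsilyl enol ether of 6 (C9(OSiEt3)=C5; acetyl ketone free)
Conditions: RhCl(PPh3)3 (1 mol %), Et3SiH (1.3 equiv), toluene, 50 °C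
Reagents that add atoms: triethylsilane CC[SiH](CC)CC
Why: Rhodium-catalysed 1,4-hydrosilylation of the enone delivers hydride to C6 and silicon to O9, giving the C9=C5 silyl enol ether as a single regioisomer and leaving the isolated ketone, the ester and the trisubstituted alkene alone; this group blocks C5 in step 6 and activates it in step 7.

Step 6
Reactants: 8 silyl enol ether
Product: 10 ring-A precursor with C1 prenyl group plus C1 tert-butyl malonyl arm plus C9 triethylsilyl enol ether plus C7 ethyl ester, via lithium enolate 9 (not isolated)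
Conditions: LiHMDS (2.2 equiv), THF, −78 °C; Boc2O (1.1 equiv), −78 → −30 °C; aq NH4Cl
Reagents that add atoms: di-tert-butyl dicarbonate CC(C)(C)OC(=O)OC(=O)OC(C)(C)C
Why: Claisen-type C-acylation (tert-butoxycarbonylation) of a lithium enolate: with C9 masked the acetyl methyl group is the only ketone α-position left, the hindered ester α-hydrogen at C7 is far less acidic, and the second equivalent of base stores the product as its enolate.

Step 7
Reactants: 10 precursor
Product: 13 ethyl 8,8-dimethyl-2,4,9-trioxo-1-prenylbicyclo[3.3.1]nonane-7-carboxylate (C5–H; both C7 epimers), via acylketene 11 (not isolated), via triethylsilyl vinylogous ester 12 (not isolated)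
Conditions: toluene (0.005 M), 110 °C, slow distillation of toluene/t-BuOH with solvent make-up; then 0.5 M HCl, THF, 0 °C
Reagents that add atoms: none
Why: Proposed new method: the enol tautomer of the tert-butyl β-ketoester loses tert-butanol through a six-centre retro-ene-type elimination and gives acylketene 11, in which the in-plane π* orbital of C4=O faces C5 as soon as the C1 arm is pseudoaxial on ring A. C5 of the silyl enol ether then bonds to C4 while silicon passes from O9 to O4 within a six-membered array, the silicon counterpart of the ene-like addition of an enol, which restores the C9 ketone and leaves 12, hydrolysed to 13 on work-up. The closest known reaction types are the thermolysis of tert-butyl β-ketoesters and dioxinones to acylketenes, the six-membered lactonisation of such ketenes by a tethered hydroxyl group and their intermolecular capture by enol ethers; a concerted hetero-[4+2] addition cannot operate here, since O2 and C9 are joined through C1 alone and would have to close an oxetane. Ring B (C1–C2–C3–C4–C5–C9) is the only ring closed, in a 6-(enolendo)-exo-dig mode with respect to C4=O, with C1 to C5 already lying in the plane they occupy in the product. The only new stereocentre, C5, is controlled by the C1 stereocentre through the tether, because the three-atom arm can reach C5 only on the ring face that it occupies itself. The selectivity needed is C- over O-acylation, secured by the silyl cap on O9, while high dilution counters ketene dimerisation and removal of tert-butanol by distillation counters its re-addition.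

Step 8
Reactants: 13 trione ethyl ester
Product: 14 allyl 8,8-dimethyl-2,4,9-trioxo-1-prenylbicyclo[3.3.1]nonane-7-carboxylate (7-exo ester, cis to the C1 prenyl group and trans to the C2–C4 bridge)
Conditions: NaOCH2CH=CH2 (3 equiv), allyl alcohol, 90 °C; then 1 M HCl
Reagents that add atoms: allyl alcohol C=CCO
Why: Alkoxide-mediated ester epimerisation combined with transesterification: the trione is shielded from retro-Claisen cleavage as its delocalised enolate, reversible deprotonation at C7 funnels both epimers into the exo ester (equatorial on chair ring A, whereas the endo ester forces ring A into a boat) and so sets C7, and the excess alcohol turns the ethyl ester into an allyl ester that can later be removed without hydroxide.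

Step 9
Reactants: 14 exo allyl ester
Product: 15 allyl 4-methoxy-8,8-dimethyl-2,9-dioxo-1-prenylbicyclo[3.3.1]non-3-ene-7-carboxylate
Conditions: Me2SO4 (1.2 equiv), K2CO3 (1.5 equiv), acetone, rt → 40 °C
Reagents that add atoms: dimethyl sulfate COS(=O)(=O)OC
Why: Enolate O-alkylation of the vinylogous acid: the oxygen on C4, next to the C5–H bridgehead, is much less shielded than the oxygen on C2 next to quaternary C1, so the 4-methoxy isomer should dominate, and the acidic trione is masked for the organometallic steps.

Step 10
Reactants: 15 methyl enol ether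
Product: 16 4-methoxy-8,8-dimethyl-2,9-dioxo-1-prenylbicyclo[3.3.1]non-3-ene-7-exo-carboxylic acid
Conditions: Pd(PPh3)4 (5 mol %), PhNHMe (3 equiv), THF, rt
Reagents that add atoms: none
Why: Tsuji–Trost deallylation: zerovalent palladium ionises only the allyl ester and N-methylaniline traps the allyl unit, so the acid is freed under neutral conditions that leave the vinylogous methyl ester (which hydroxide would also attack) and C7 untouched.

Step 11
Reactants: 16 acid
Product: 18 C7 diazomethyl ketone, via acid chloride 17 (not isolated)
Conditions: 1-chloro-N,N,2-trimethylprop-1-en-1-amine (1.2 equiv), CH2Cl2, 0 °C; then CH2N2 (4 equiv), Et2O, 0 °C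
Reagents that add atoms: diazomethane C=[N+]=[N-]
Why: First stage of the Arndt–Eistert homologation: the chloroenamine makes the acid chloride without releasing HCl, so the prenyl alkene and enol ether survive, and diazomethane acylation gives the diazoketone with C7 unchanged.

Step 12
Reactants: 18 diazoketone
Product: 20 C7 acetic acid (one-carbon homologue of 16), via ketene 19 (not isolated)
Conditions: AgO2CPh (10 mol %), Et3N, THF–H2O (9:1), rt, dark
Reagents that add atoms: water O
Why: Wolff rearrangement: the 1,2-shift of C7 proceeds with retention of configuration and water adds to ketene 19, so the exo stereocentre passes unchanged into the homologous acid.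

Step 13
Reactants: 20 homologous acid
Product: 21 N-(acyloxy)phthalimide redox-active ester of 20
Conditions: N-hydroxyphthalimide (1.1 equiv), DIC (1.1 equiv), DMAP (10 mol %), CH2Cl2, rt
Reagents that add atoms: N-hydroxyphthalimide O=C1c2ccccc2C(=O)N1O
Why: Steglich-type carbodiimide esterification of an unhindered primary acetic acid; no other group in 20 is acylated or activated.

Step 14
Reactants: 22 6-methylhept-5-en-2-one
Product: 24 6-methylhept-5-en-1-yne, via enol phosphate 23 (not isolated)
Conditions: LDA (1.05 equiv), THF, −78 °C; ClP(O)(OEt)2; LDA (2.3 equiv), −78 °C → rt; H2O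
Reagents that add atoms: none
Why: Methyl ketone to terminal alkyne conversion by kinetic enolisation at the methyl group, enol phosphate formation and base-induced elimination.

Step 15
Reactants: 24 alkyne
Product: 26 (E)-1-iodo-2,6-dimethylhepta-1,5-diene, via alkenylalane 25 (not isolated)
Conditions: AlMe3 (2 equiv), Cp2ZrCl2 (25 mol %), CH2Cl2, 0 °C → rt; then I2, THF, −30 °C
Reagents that add atoms: trimethylaluminium C[Al](C)C; iodine II
Why: Negishi zirconium-catalysed carboalumination adds methyl and aluminium syn across the alkyne with aluminium at the terminus, and iodinolysis with retention fixes the E geometry of the future C2'=C3' bond.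

Step 16
Reactants: 21 redox-active ester; 26 alkenyl iodide
Product: 29 7-exo-geranyl-4-methoxy-8,8-dimethyl-1-prenylbicyclo[3.3.1]non-3-ene-2,9-dione (C5–H), via alkenyllithium 27 (not isolated), via alkenylzinc chloride 28 (not isolated)
Conditions: 26 (3 equiv), t-BuLi (2 equiv per 26), Et2O, −78 °C; ZnCl2, THF, −78 °C → rt; then 21, Ni(acac)2 (10 mol %), 2,2'-bipyridine (10 mol %), THF–DMF, rt
Reagents that add atoms: none
Why: Nickel-catalysed decarboxylative alkenylation of a redox-active ester with an alkenylzinc reagent (decarboxylative Negishi-type coupling): the radical forms at the primary carbon C1' so C7 is not touched, the alkenyl geometry is retained through exchange, transmetalation and coupling, and ketones, the enol ether and alkenes tolerate the organozinc.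

Step 17
Reactants: 29 geranyl compound; 30 prenyl bromide
Product: 32 7-exo-geranyl-4-methoxy-8,8-dimethyl-1,5-diprenylbicyclo[3.3.1]non-3-ene-2,9-dione, via bridgehead organolithium 31 (not isolated)
Conditions: LDA (1.5 equiv), THF, −78 °C; 30 (3 equiv), −78 → −30 °C
Reagents that add atoms: none
Why: Bridgehead lithiation–alkylation of a bicyclo[3.3.1]nonanetrione enol ether, an established reaction type; it is placed after step 16 because a C7 ester would have been deprotonated first, and the cage allows substitution at C5 only with retention, which sets the quaternary C5 centre.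

Step 18
Reactants: 33 3,4-dihydroxybenzoic acid
Product: 34 tert-butyldimethylsilyl 3,4-bis(tert-butyldimethylsilyloxy)benzoate
Conditions: TBSCl (3.5 equiv), imidazole (7 equiv), DMF, rt
Reagents that add atoms: tert-butyldimethylsilyl chloride CC(C)(C)[Si](C)(C)Cl
Why: Exhaustive silylation protects both phenols as base-labile aryl silyl ethers and turns the acid into a silyl ester ready for neutral activation.

Step 19
Reactants: 34 tris-silyl compound
Product: 35 3,4-bis(tert-butyldimethylsilyloxy)benzoyl chloride
Conditions: (COCl)2 (1.2 equiv), DMF (cat.), CH2Cl2, 0 °C → rt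
Reagents that add atoms: oxalyl chloride O=C(Cl)C(=O)Cl
Why: Conversion of a silyl ester into the acid chloride with oxalyl chloride and catalytic DMF releases no HCl, so the aryl silyl ethers stay in place.

Step 20
Reactants: 32 diprenyl compound; 35 aroyl chloride
Product: 37 C3-[3,4-bis(tert-butyldimethylsilyloxy)benzoyl] derivative of 32, via C3 vinyllithium 36 (not isolated)
Conditions: LiTMP (2 equiv), THF, −78 °C; 35 (2.5 equiv), −78 → 0 °C
Reagents that add atoms: none
Why: Vinylic lithiation at C3, the only remaining acidic position, flanked by the C2 carbonyl and the C4 methoxy group, followed by C-acylation with the acid chloride; no stereocentre is affected.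

Step 21
Reactants: 37 protected target
Product: 38 oblongifolin B
Conditions: LiOH (1 M aq, excess), 1,4-dioxane, 90 °C, argon; then cold 1 M HCl
Reagents that add atoms: lithium hydroxide [Li+].[OH-]
Why: Hydroxide cleaves the two aryl silyl ethers at silicon and hydrolyses the doubly activated vinylogous methyl ester by addition–elimination at C4; the resulting stable enolate resists deacylation, and basic conditions avoid the acid-induced cyclisation of the prenyl groups onto the enol.

## Compound list

1 | Hagemann's ester, ethyl 2-methyl-4-oxocyclohex-2-ene-1-carboxylate (racemic) | CCOC(=O)C1CCC(=O)C=C1C | starting material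
2 | lithium enolate (C1=C9) of ethyl 2,2-dimethyl-4-oxocyclohexane-1-carboxylate | CCOC(=O)C1CCC([O-])=CC1(C)C.[Li+] | intermediate
3 | ethyl 3-(1-hydroxyethyl)-2,2-dimethyl-4-oxocyclohexane-1-carboxylate (diastereomer mixture) | CCOC(=O)C1CCC(=O)C(C(C)O)C1(C)C | intermediate
4 | ethyl 3-acetyl-2,2-dimethyl-4-oxocyclohexane-1-carboxylate (racemic at C7) | CCOC(=O)C1CCC(=O)C(C(C)=O)C1(C)C | intermediate
5 | prenyl acetate | CC(=O)OCC=C(C)C | starting material
6 | ethyl 3-acetyl-2,2-dimethyl-3-prenyl-4-oxocyclohexane-1-carboxylate, C1 as in the target, both C7 epimers | CCOC(=O)C1CCC(=O)[C@@](CC=C(C)C)(C(C)=O)C1(C)C | intermediate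
7 | C5=C6 enone of 6, C7 labile | CCOC(=O)C1C=CC(=O)[C@@](CC=C(C)C)(C(C)=O)C1(C)C | intermediate
8 | C9=C5 triethylsilyl enol ether of 6 | CCOC(=O)C1CC=C(O[Si](CC)(CC)CC)[C@@](CC=C(C)C)(C(C)=O)C1(C)C | intermediate
9 | lithium enolate of the acetyl group of 8 | CCOC(=O)C1CC=C(O[Si](CC)(CC)CC)[C@@](CC=C(C)C)(C([O-])=C)C1(C)C.[Li+] | intermediate
10 | key-step precursor: C1 prenyl, C1 tert-butyl malonyl arm, C9 triethylsilyl enol ether, C7 ethyl ester | CCOC(=O)C1CC=C(O[Si](CC)(CC)CC)[C@@](CC=C(C)C)(C(=O)CC(=O)OC(C)(C)C)C1(C)C | intermediate
11 | acylketene from 10 | CCOC(=O)C1CC=C(O[Si](CC)(CC)CC)[C@@](CC=C(C)C)(C(=O)C=C=O)C1(C)C | intermediate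
12 | 4-triethylsilyloxy enone (silyl vinylogous ester) of 13 | CCOC(=O)C1C[C@@H]2C(=O)[C@@](CC=C(C)C)(C(=O)C=C2O[Si](CC)(CC)CC)C1(C)C | intermediate
13 | key-step product: ethyl 8,8-dimethyl-2,4,9-trioxo-1-prenylbicyclo[3.3.1]nonane-7-carboxylate, C5–H, both C7 epimers | CCOC(=O)C1C[C@@H]2C(=O)[C@@](CC=C(C)C)(C(=O)CC2=O)C1(C)C | intermediate
14 | 7-exo allyl ester of the trione | C=CCOC(=O)[C@@H]1C[C@@H]2C(=O)[C@@](CC=C(C)C)(C(=O)CC2=O)C1(C)C | intermediate
15 | 4-methoxy enone, 7-exo allyl ester | C=CCOC(=O)[C@@H]1C[C@@H]2C(=O)[C@@](CC=C(C)C)(C(=O)C=C2OC)C1(C)C | intermediate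
16 | 4-methoxy enone, 7-exo carboxylic acid | OC(=O)[C@@H]1C[C@@H]2C(=O)[C@@](CC=C(C)C)(C(=O)C=C2OC)C1(C)C | intermediate
17 | acid chloride of 16 | ClC(=O)[C@@H]1C[C@@H]2C(=O)[C@@](CC=C(C)C)(C(=O)C=C2OC)C1(C)C | intermediate
18 | C7 diazomethyl ketone | [N-]=[N+]=CC(=O)[C@@H]1C[C@@H]2C(=O)[C@@](CC=C(C)C)(C(=O)C=C2OC)C1(C)C | intermediate
19 | ketene from 18 | O=C=C[C@@H]1C[C@@H]2C(=O)[C@@](CC=C(C)C)(C(=O)C=C2OC)C1(C)C | intermediate
20 | C7 acetic acid | OC(=O)C[C@@H]1C[C@@H]2C(=O)[C@@](CC=C(C)C)(C(=O)C=C2OC)C1(C)C | intermediate
21 | N-(acyloxy)phthalimide ester of 20 | O=C(C[C@@H]1C[C@@H]2C(=O)[C@@](CC=C(C)C)(C(=O)C=C2OC)C1(C)C)ON3C(=O)c4ccccc4C3=O | intermediate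
22 | 6-methylhept-5-en-2-one | CC(=O)CCC=C(C)C | starting material
23 | diethyl 6-methylhepta-1,5-dien-2-yl phosphate | C=C(CCC=C(C)C)OP(=O)(OCC)OCC | intermediate
24 | 6-methylhept-5-en-1-yne | C#CCCC=C(C)C | intermediate
25 | (E)-(2,6-dimethylhepta-1,5-dienyl)dimethylalane | CC(C)=CCC/C(C)=C/[Al](C)C | intermediate
26 | (E)-1-iodo-2,6-dimethylhepta-1,5-diene | CC(C)=CCC/C(C)=C/I | intermediate
27 | (E)-2,6-dimethylhepta-1,5-dienyllithium | CC(C)=CCC/C(C)=C/[Li] | intermediate
28 | (E)-2,6-dimethylhepta-1,5-dienylzinc chloride | CC(C)=CCC/C(C)=C/[Zn]Cl | intermediate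
29 | 7-exo-geranyl-4-methoxy-8,8-dimethyl-1-prenylbicyclo[3.3.1]non-3-ene-2,9-dione | CC(C)=CCC/C(C)=C/C[C@@H]1C[C@@H]2C(=O)[C@@](CC=C(C)C)(C(=O)C=C2OC)C1(C)C | intermediate
30 | prenyl bromide | CC(C)=CCBr | starting material
31 | C5 bridgehead organolithium of 29 | CC(C)=CCC/C(C)=C/C[C@@H]1C[C@]2([Li])C(=O)[C@@](CC=C(C)C)(C(=O)C=C2OC)C1(C)C | intermediate
32 | 7-exo-geranyl-4-methoxy-8,8-dimethyl-1,5-diprenylbicyclo[3.3.1]non-3-ene-2,9-dione | CC(C)=CCC/C(C)=C/C[C@@H]1C[C@]2(CC=C(C)C)C(=O)[C@@](CC=C(C)C)(C(=O)C=C2OC)C1(C)C | intermediate
33 | 3,4-dihydroxybenzoic acid | O=C(O)c1ccc(O)c(O)c1 | starting material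
34 | tert-butyldimethylsilyl 3,4-bis(tert-butyldimethylsilyloxy)benzoate | CC(C)(C)[Si](C)(C)OC(=O)c1ccc(O[Si](C)(C)C(C)(C)C)c(O[Si](C)(C)C(C)(C)C)c1 | intermediate
35 | 3,4-bis(tert-butyldimethylsilyloxy)benzoyl chloride | O=C(Cl)c1ccc(O[Si](C)(C)C(C)(C)C)c(O[Si](C)(C)C(C)(C)C)c1 | intermediate
36 | C3 vinyllithium of 32 | CC(C)=CCC/C(C)=C/C[C@@H]1C[C@]2(CC=C(C)C)C(=O)[C@@](CC=C(C)C)(C(=O)C([Li])=C2OC)C1(C)C | intermediate
37 | O-methyl, bis-O-silyl oblongifolin B | CC(C)=CCC/C(C)=C/C[C@@H]1C[C@]2(CC=C(C)C)C(=O)[C@@](CC=C(C)C)(C(=O)C(C(=O)c3ccc(O[Si](C)(C)C(C)(C)C)c(O[Si](C)(C)C(C)(C)C)c3)=C2OC)C1(C)C | intermediate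
38 | oblongifolin B | CC(C)=CCC/C(C)=C/C[C@@H]1C[C@]2(CC=C(C)C)C(=O)[C@@](CC=C(C)C)(C(=O)C(C(=O)c3ccc(O)c(O)c3)=C2O)C1(C)C | target

## Step count and risks

Total step count: 21.
Longest linear sequence: 17 steps (1–13, 16, 17, 20, 21).

**Step 7 (key step).**
- Several processes may consume the ketene or its precursor before C5 reaches C4.
- Migration of the silyl group from O9 to the β-ketoester enol would shut down the loss of tert-butanol.
- The 1,5-diene C5=C9–C1–CH2–CH=CMe2 may undergo a Cope rearrangement, and the C1 prenyl double bond may capture the ketene in an ene-type reaction.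
- The C7 epimer whose ester is syn-axial to the arm has to close through a boat and will react more slowly.

The fallback sets out from 1 and comes back at 13, using known chemistry. Hagemann's ester 1 is alkylated at its enone α-carbon (the future C1) with prenyl bromide 30 (KOt-Bu, t-BuOH) to give ethyl 2-methyl-3-prenyl-4-oxocyclohex-2-ene-1-carboxylate F1. Conjugate addition of Me2CuLi in the presence of Me3SiCl gives the tetrasubstituted trimethylsilyl enol ether F2. An Effenberger cyclisation with malonyl dichloride (CH2Cl2, −20 °C, then aq KOH, BnEt3NCl) forms C1–C2 and C4–C5 in one operation and gives 13 as a racemate. The antipodes are then parted at acid 16 by the salt resolution described for step 3.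

**Step 3.**
- Facial selectivity may be poor for the C7 antipode in which the pseudoaxial C8 methyl group shields the face that the catalyst prefers.
- Bond formation between two fully substituted carbons may be slow.
- Some attack at the substituted allyl terminus may occur.

The fallback sets out from 4 and comes back at 16, replacing asymmetric catalysis by classical resolution. Compound 4 is prenylated with an achiral catalyst (Pd(PPh3)4, Cs2CO3) to racemic 6, which runs through steps 4 to 10 unchanged. Racemic 16, a single diastereomer after step 8, is resolved by fractional crystallisation of its (S)-1-phenylethylammonium salt F3, or of the salt of the antipodal amine, whichever carries the wanted acid. Acidification returns enantiopure 16.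

**Step 16.**
- The primary radical next to the congested C7/C8 region may be reduced by hydrogen abstraction before nickel captures it.
- The redox-active ester may be cleaved by the organozinc without decarboxylation.

The fallback sets out from 16 and comes back at 29. It bypasses steps 11–13 by keeping the carboxyl carbon as C1' and using a polar coupling.
- Acid 16 is converted into S-ethyl thioester F4 (EtSH, DCC, DMAP).
- Fukuyama reduction (Et3SiH, Pd/C, acetone) gives aldehyde F5.
- NaBH4 in MeOH at −78 °C reduces only the aldehyde, giving primary alcohol F6.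
- Appel-type iodination (I2, PPh3, imidazole) gives iodide F7.
- Zinc insertion (Zn, LiCl, THF) gives alkylzinc iodide F8.
- Negishi coupling of F8 with alkenyl iodide 26 (PdCl2(dppf), THF) gives 29 with retention of the E geometry.

## Further compounds

F1 | step 7 | ethyl 2-methyl-3-(3-methylbut-2-enyl)-4-oxocyclohex-2-ene-1-carboxylate | CCOC(=O)C1CCC(=O)C(CC=C(C)C)=C1C
F2 | step 7 | ethyl 2,2-dimethyl-3-(3-methylbut-2-enyl)-4-(trimethylsilyloxy)cyclohex-3-ene-1-carboxylate | CCOC(=O)C1CCC(O[Si](C)(C)C)=C(CC=C(C)C)C1(C)C
F3 | step 3 | (S)-1-phenylethylammonium salt of 16 | C[C@H]([NH3+])c1ccccc1.[O-]C(=O)[C@@H]1C[C@@H]2C(=O)[C@@](CC=C(C)C)(C(=O)C=C2OC)C1(C)C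
F4 | step 16 | S-ethyl thioester of 16 | CCSC(=O)[C@@H]1C[C@@H]2C(=O)[C@@](CC=C(C)C)(C(=O)C=C2OC)C1(C)C
F5 | step 16 | 7-exo carbaldehyde | O=C[C@@H]1C[C@@H]2C(=O)[C@@](CC=C(C)C)(C(=O)C=C2OC)C1(C)C
F6 | step 16 | 7-exo hydroxymethyl compound | OC[C@@H]1C[C@@H]2C(=O)[C@@](CC=C(C)C)(C(=O)C=C2OC)C1(C)C
F7 | step 16 | 7-exo iodomethyl compound | IC[C@@H]1C[C@@H]2C(=O)[C@@](CC=C(C)C)(C(=O)C=C2OC)C1(C)C
F8 | step 16 | 7-exo (iodozincio)methyl compound | I[Zn]C[C@@H]1C[C@@H]2C(=O)[C@@](CC=C(C)C)(C(=O)C=C2OC)C1(C)C
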